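**Retrosynthetic overview**
- Feature: in benzoyl ring A, the carbon bearing the diaryl ether oxygen (A-1) is next to the carbon bearing the lactone carbonyl (A-6), and A-6 lies beside oxygenated A-5. Ring A is therefore a 3-alkoxyaryne (A-1≡A-6) that took an O-nucleophile at the far carbon and an acyl group at the near one. The two oxygens of seven-membered ring C sit on adjacent carbons C-6 and C-5 of chromene ring B.
- Disconnections: the three MOM ethers (step 18). Then the lactone bond C(=O)–O-5 of ring C, back to hydroxy diethylamide 32 (step 17). Then, in one operation, the ether bond O-6–A-1 and the bond A-6–C(=O), back to silylaryl triflate 11 and catechol monocarbamate 27 (step 16).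
- 11 comes from phloroglucinol by two carbamate-directed metalations (silicon first, then prenyl). 27 comes from 2,5-dihydroxybenzaldehyde; its single diethylcarbamate first directs the C-6 hydroxylation and later serves as the acyl donor.
- Ring order: benzene rings A and B are bought, pyran ring D is closed in step 11, and dioxepinone ring C is closed last, in step 17.

Key step: step 16

Remark on the chemistry: ring A is numbered A-1 (ether O), A-2 (prenyl), A-3 (O), A-4 (H), A-5 (O), A-6 (C=O). Rings B and D carry 2H-chromene locants. MOM = methoxymethyl and prenyl = 3-methylbut-2-enyl. The target has no stereocentre and no double bond with E/Z isomerism, so no step has to set configuration.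

**Ring A fragment**

Step 1
Reactants: 1 phloroglucinol
Product: 2 3,5-bis(methoxymethoxy)phenol
Conditions: MOMCl (2 equiv), i-Pr2NEt, THF–DMF, 0 °C → rt; chromatography
Reagents that add atoms: chloromethyl methyl ether (MOMCl), COCCl
Why: Base-mediated O-alkylation of a phenol with an α-chloro ether (MOM ether formation); the three hydroxy groups of 1 are equivalent, so two equivalents of MOMCl should give the bis-ether as the main member of a statistical set that chromatography separates.

Step 2
Reactants: 2 3,5-bis(methoxymethoxy)phenol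
Product: 3 3,5-bis(methoxymethoxy)phenyl N,N-diethylcarbamate
Conditions: ClC(O)NEt2, K2CO3, MeCN, reflux
Reagents that add atoms: N,N-diethylcarbamoyl chloride, CCN(CC)C(=O)Cl
Why: O-Carbamoylation (acyl substitution at the carbamoyl chloride by the phenoxide) places the strongest oxygen-based metalation director on the oxygen that will later leave as triflate.

Step 3
Reactants: 3 3,5-bis(methoxymethoxy)phenyl N,N-diethylcarbamate
Product: 5 3,5-bis(methoxymethoxy)-2-(trimethylsilyl)phenyl N,N-diethylcarbamate, via aryllithium 4 (not isolated)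
Conditions: s-BuLi, TMEDA, THF, −78 °C; then TMSCl, −78 °C → rt
Reagents that add atoms: chlorotrimethylsilane (TMSCl), C[Si](C)(C)Cl
Why: Directed ortho-metalation, in which the carbamate and a meta-related MOM ether act together on their common ortho position, so this site should be lithiated in preference to the one between the two weaker MOM directors, and at −78 °C the diethylcarbamate does not yet undergo the anionic Fries shift before TMSCl traps 4.

Step 4
Reactants: 5 3,5-bis(methoxymethoxy)-2-(trimethylsilyl)phenyl N,N-diethylcarbamate, 6 prenyl bromide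
Product: 9 3,5-bis(methoxymethoxy)-2-(3-methylbut-2-enyl)-6-(trimethylsilyl)phenyl N,N-diethylcarbamate, via aryllithium 7 (not isolated), via arylcopper 8 (not isolated)
Conditions: s-BuLi, TMEDA, THF, −78 °C; CuBr·SMe2, −78 °C; then 6, −78 → 0 °C
Reagents that add atoms: none
Why: Second directed ortho-metalation at the only C–H left beside the carbamate, transmetalation to monovalent copper (which stops the anionic ortho-Fries shift on warming) and SN2 allylation at the unhindered CH2 terminus of 6; silicon goes in first so that no benzylic-allylic CH2 group is ever exposed to s-BuLi.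

Step 5
Reactants: 9 3,5-bis(methoxymethoxy)-2-(3-methylbut-2-enyl)-6-(trimethylsilyl)phenyl N,N-diethylcarbamate
Product: 10 3,5-bis(methoxymethoxy)-2-(3-methylbut-2-enyl)-6-(trimethylsilyl)phenol
Conditions: LiAlH4, THF, 0 °C → reflux; Na2SO4·10H2O work-up
Reagents that add atoms: none
Why: Reductive cleavage of an aryl carbamate by hydride (acyl substitution with loss of the aryloxide) works on doubly ortho-substituted diethylcarbamates that resist hydrolysis, leaves aryl–Si, MOM and alkene untouched, and the non-acidic work-up avoids protodesilylation of the electron-rich arylsilane.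

Step 6
Reactants: 10 3,5-bis(methoxymethoxy)-2-(3-methylbut-2-enyl)-6-(trimethylsilyl)phenol
Product: 11 3,5-bis(methoxymethoxy)-2-(3-methylbut-2-enyl)-6-(trimethylsilyl)phenyl trifluoromethanesulfonate
Conditions: Tf2O, pyridine, CH2Cl2, −78 → 0 °C
Reagents that add atoms: trifluoromethanesulfonic anhydride (Tf2O), O=S(=O)(OS(=O)(=O)C(F)(F)F)C(F)(F)F
Why: O-Sulfonylation of the phenol under pyridine buffering gives the ortho-silylaryl triflate, the standard fluoride-triggered aryne precursor, and the same operation is routine for 6-alkyl-2-silylphenols.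

**Ring B fragment**

Step 7
Reactants: 12 2,5-dihydroxybenzaldehyde
Product: 13 3-formyl-4-hydroxyphenyl N,N-diethylcarbamate
Conditions: ClC(O)NEt2 (1 equiv), Et3N, DMAP (cat.), CH2Cl2, reflux
Reagents that add atoms: N,N-diethylcarbamoyl chloride, CCN(CC)C(=O)Cl
Why: Chemoselective O-carbamoylation, because the 2-OH is held in a hydrogen bond to the aldehyde and only the free 5-OH should be acylated by the DMAP-activated carbamoyl chloride.

Step 8
Reactants: 13 3-formyl-4-hydroxyphenyl N,N-diethylcarbamate
Product: 14 3-formyl-4-(methoxymethoxy)phenyl N,N-diethylcarbamate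
Conditions: MOMCl, i-Pr2NEt, CH2Cl2, 0 °C → rt
Reagents that add atoms: chloromethyl methyl ether (MOMCl), COCCl
Why: MOM ether formation (O-alkylation) at the one remaining phenol, which fixes the future C-8 oxygen as the protected one.

Step 9
Reactants: 14 3-formyl-4-(methoxymethoxy)phenyl N,N-diethylcarbamate
Product: 16 3-hydroxy-4-(methoxymethoxy)phenyl N,N-diethylcarbamate, via aryl formate 15 (not isolated)
Conditions: mCPBA, CH2Cl2, rt; then K2CO3 (cat.), MeOH, 0 °C
Reagents that add atoms: 3-chloroperbenzoic acid (mCPBA), OOC(=O)c1cccc(Cl)c1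
Why: Baeyer–Villiger oxidation of an ortho-alkoxybenzaldehyde (aryl migration), carried out before any alkene is present, followed by mild transesterification of the formate, to which the diethylcarbamate is inert.

Step 10
Reactants: 16 3-hydroxy-4-(methoxymethoxy)phenyl N,N-diethylcarbamate, 17 3-chloro-3-methylbut-1-yne
Product: 18 4-(methoxymethoxy)-3-[(2-methylbut-3-yn-2-yl)oxy]phenyl N,N-diethylcarbamate
Conditions: DBU, CuCl2·2H2O (1 mol %), MeCN, 0 °C
Reagents that add atoms: none
Why: Copper-catalysed O-propargylation of a phenol with a tertiary propargylic chloride, the standard entry to aryl 1,1-dimethylpropargyl ethers, which tolerates ortho substituents.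

Step 11
Reactants: 18 4-(methoxymethoxy)-3-[(2-methylbut-3-yn-2-yl)oxy]phenyl N,N-diethylcarbamate
Product: 20 8-(methoxymethoxy)-2,2-dimethyl-2H-chromen-5-yl N,N-diethylcarbamate, via allenylphenol 19 (not isolated)
Conditions: o-xylene, 140 °C
Reagents that add atoms: none
Why: Aromatic propargyl Claisen rearrangement to the only free ortho carbon (the other carries the MOM ether), tautomerisation to 19, 1,5-hydrogen shift and oxa-6π electrocyclisation close pyran ring D.

Step 12
Reactants: 20 8-(methoxymethoxy)-2,2-dimethyl-2H-chromen-5-yl N,N-diethylcarbamate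
Product: 23 6-hydroxy-8-(methoxymethoxy)-2,2-dimethyl-2H-chromen-5-yl N,N-diethylcarbamate, via aryllithium 21 (not isolated), via dimethyl boronate 22 (not isolated)
Conditions: s-BuLi, TMEDA, THF, −78 °C; B(OMe)3, −78 → 0 °C; then 30% H2O2, AcOH, 0 °C → rt
Reagents that add atoms: hydrogen peroxide, OO
Why: Directed ortho-metalation at C-6 beside the carbamate (a stronger director than the C-8 MOM ether), borylation and oxidative boron-to-oxygen 1,2-migration; H2O2 in AcOH should not epoxidise the chromene and does not create a basic phenoxide beside the carbamate.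

Step 13
Reactants: 23 6-hydroxy-8-(methoxymethoxy)-2,2-dimethyl-2H-chromen-5-yl N,N-diethylcarbamate, 17 3-chloro-3-methylbut-1-yne
Product: 24 8-(methoxymethoxy)-2,2-dimethyl-6-[(2-methylbut-3-yn-2-yl)oxy]-2H-chromen-5-yl N,N-diethylcarbamate
Conditions: DBU, CuCl2·2H2O (1 mol %), MeCN, 0 °C
Reagents that add atoms: none
Why: The same copper-catalysed O-propargylation as in step 10, and at 0 °C the diethylcarbamate is too poor an electrophile to move to the neighbouring oxygen.

Step 14
Reactants: 24 8-(methoxymethoxy)-2,2-dimethyl-6-[(2-methylbut-3-yn-2-yl)oxy]-2H-chromen-5-yl N,N-diethylcarbamate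
Product: 25 8-(methoxymethoxy)-2,2-dimethyl-6-[(2-methylbut-3-en-2-yl)oxy]-2H-chromen-5-yl N,N-diethylcarbamate
Conditions: H2 (1 atm), Pd/CaCO3 poisoned with Pb(OAc)2, quinoline, EtOAc, rt
Reagents that add atoms: none
Why: Semihydrogenation of a terminal alkyne over poisoned palladium, in which the internal, conjugated chromene alkene is reduced far more slowly.

Step 15
Reactants: 25 8-(methoxymethoxy)-2,2-dimethyl-6-[(2-methylbut-3-en-2-yl)oxy]-2H-chromen-5-yl N,N-diethylcarbamate
Product: 27 6-hydroxy-8-(methoxymethoxy)-2,2-dimethyl-7-(3-methylbut-2-enyl)-2H-chromen-5-yl N,N-diethylcarbamate, via cyclohexadienone 26 (not isolated)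
Conditions: toluene, 110 °C (sealed tube)
Reagents that add atoms: none
Why: Aromatic Claisen rearrangement ([3,3]-sigmatropic) to C-7, the only free ortho position, whose allyl inversion turns the reverse-prenyl ether into a linear C-prenyl group, and rearomatisation of 26 frees the C-6 phenol.

**Fragment union and endgame**

Step 16
Reactants: 27 6-hydroxy-8-(methoxymethoxy)-2,2-dimethyl-7-(3-methylbut-2-enyl)-2H-chromen-5-yl N,N-diethylcarbamate, 11 3,5-bis(methoxymethoxy)-2-(3-methylbut-2-enyl)-6-(trimethylsilyl)phenyl trifluoromethanesulfonate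
Product: 32 N,N-diethyl-2-{[5-hydroxy-8-(methoxymethoxy)-2,2-dimethyl-7-(3-methylbut-2-enyl)-2H-chromen-6-yl]oxy}-4,6-bis(methoxymethoxy)-3-(3-methylbut-2-enyl)benzamide, via sodium phenoxide 28 (not isolated), via aryne 29 (not isolated), via aryl anion 30 (not isolated), via tetrahedral adduct 31 (not isolated)
Conditions: 27, NaH, THF, 0 °C; then KF, 18-crown-6, 11 (1.5 equiv, slow addition), THF, 0 °C → rt; H2O
Reagents that add atoms: none
Why: Proposed new method: fluoride attacks the silicon of 11 and triflate leaves to give aryne 29 (A-1≡A-6), phenoxide 28 adds through O-6 to A-1 (new diaryl ether C–O bond), and aryl anion 30, formed at A-6, attacks the carbonyl of the carbamate on the neighbouring oxygen O-5 (new aryl–C(=O) bond) to give adduct 31. The closest known reaction types are the fluoride-induced annulation of arynes with salicylates, where phenoxide addition is followed by intramolecular acyl capture through a six-membered transition state to give xanthones, and the anionic ortho- and remote Fries rearrangements, where aryl anions take the carbamoyl group of an aryl O-carbamate; the untested element is their combination through a relay one atom longer. No ring is closed and no stereocentre remains, because the seven-membered cyclic adduct 31 collapses by expelling the ring-B aryloxide, a far better leaving group than diethylamide, so open-chain 32 should result after protonation. The step needs attack at A-1, next to the prenyl group, and not at A-6; the inductive pull of the A-5 MOM-oxy group polarises and distorts the aryne so that the nucleophile goes to the remote carbon and the charge builds up beside oxygen, a bias that should outweigh the steric cost of the flexible prenyl chain. The step also needs acyl capture to outrun protonation, which is why the phenol is deprotonated beforehand with NaH (hydrogen leaves the flask), THF replaces the more acidic MeCN, and 11 is added slowly so that ene and cycloaddition reactions of the aryne with the alkenes stay behind the much faster phenoxide addition. Which catechol oxygen becomes the ether and which the ester is fixed by the position of the carbamate set in step 12; a diethylcarbamate is the acyl donor that tolerates a neighbouring phenoxide, and both carbons ortho to it are substituted, so A-6 is its only carbanion partner.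

Step 17
Reactants: 32 N,N-diethyl-2-{[5-hydroxy-8-(methoxymethoxy)-2,2-dimethyl-7-(3-methylbut-2-enyl)-2H-chromen-6-yl]oxy}-4,6-bis(methoxymethoxy)-3-(3-methylbut-2-enyl)benzamide
Product: 35 tris-MOM-protected depsidone (lactone between A-6 C=O and O-5), via triflyloxyiminium triflate 33 (not isolated), via cyclic aryloxyiminium triflate 34 (not isolated)
Conditions: Tf2O (1.1 equiv), 2,4,6-collidine, CH2Cl2, −78 → 0 °C; then aq. NaOAc/AcOH buffer (pH 4–5), rt
Reagents that add atoms: water, O
Why: Electrophilic amide activation with lactonisation by a tethered hydroxy group: Tf2O turns the tertiary amide into 33, the C-5 phenol displaces triflate (7-exo-trig closure of ring C) to give 34, hydrolysis at mildly acidic pH expels the protonated amine rather than the phenol, and collidine keeps strong acid away from the MOM ethers, prenyl groups and chromene.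

Step 18
Reactants: 35 tris-MOM-protected depsidone
Product: 36 target depsidone CNP0263700.0
Conditions: 2 M aq. HCl, THF–i-PrOH, 40 °C
Reagents that add atoms: none
Why: Acid-catalysed acetal hydrolysis of the three aryl MOM ethers under dilute, mildly warm conditions of the kind commonly tolerated by ortho-prenylphenols and 2,2-dimethylchromenes, while the doubly ortho-substituted aryl ester is slow to solvolyse.

**Compound list**
1 | phloroglucinol | Oc1cc(O)cc(O)c1 | starting material
2 | 3,5-bis(methoxymethoxy)phenol | COCOc1cc(O)cc(OCOC)c1 | intermediate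
3 | 3,5-bis(methoxymethoxy)phenyl N,N-diethylcarbamate | CCN(CC)C(=O)Oc1cc(OCOC)cc(OCOC)c1 | intermediate
4 | 2-lithio derivative of 3 (Li between carbamate and MOM ether) | [Li]c1c(OC(=O)N(CC)CC)cc(OCOC)cc1OCOC | intermediate
5 | 3,5-bis(methoxymethoxy)-2-(trimethylsilyl)phenyl N,N-diethylcarbamate | CCN(CC)C(=O)Oc1cc(OCOC)cc(OCOC)c1[Si](C)(C)C | intermediate
6 | prenyl bromide (1-bromo-3-methylbut-2-ene) | CC(C)=CCBr | starting material
7 | 6-lithio derivative of 5 | [Li]c1c(OCOC)cc(OCOC)c([Si](C)(C)C)c1OC(=O)N(CC)CC | intermediate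
8 | 6-cuprio derivative of 5 (arylcopper, SMe2 ligand omitted) | [Cu]c1c(OCOC)cc(OCOC)c([Si](C)(C)C)c1OC(=O)N(CC)CC | intermediate
9 | 3,5-bis(methoxymethoxy)-2-(3-methylbut-2-enyl)-6-(trimethylsilyl)phenyl N,N-diethylcarbamate | CCN(CC)C(=O)Oc1c(CC=C(C)C)c(OCOC)cc(OCOC)c1[Si](C)(C)C | intermediate
10 | 3,5-bis(methoxymethoxy)-2-(3-methylbut-2-enyl)-6-(trimethylsilyl)phenol | Oc1c(CC=C(C)C)c(OCOC)cc(OCOC)c1[Si](C)(C)C | intermediate
11 | 3,5-bis(methoxymethoxy)-2-(3-methylbut-2-enyl)-6-(trimethylsilyl)phenyl trifluoromethanesulfonate (ring A aryne precursor) | CC(C)=CCc1c(OCOC)cc(OCOC)c([Si](C)(C)C)c1OS(=O)(=O)C(F)(F)F | intermediate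
12 | 2,5-dihydroxybenzaldehyde | O=Cc1cc(O)ccc1O | starting material
13 | 3-formyl-4-hydroxyphenyl N,N-diethylcarbamate | CCN(CC)C(=O)Oc1ccc(O)c(C=O)c1 | intermediate
14 | 3-formyl-4-(methoxymethoxy)phenyl N,N-diethylcarbamate | CCN(CC)C(=O)Oc1ccc(OCOC)c(C=O)c1 | intermediate
15 | 3-(formyloxy)-4-(methoxymethoxy)phenyl N,N-diethylcarbamate | CCN(CC)C(=O)Oc1ccc(OCOC)c(OC=O)c1 | intermediate
16 | 3-hydroxy-4-(methoxymethoxy)phenyl N,N-diethylcarbamate | CCN(CC)C(=O)Oc1ccc(OCOC)c(O)c1 | intermediate
17 | 3-chloro-3-methylbut-1-yne | CC(C)(Cl)C#C | starting material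
18 | 4-(methoxymethoxy)-3-[(2-methylbut-3-yn-2-yl)oxy]phenyl N,N-diethylcarbamate | CCN(CC)C(=O)Oc1ccc(OCOC)c(OC(C)(C)C#C)c1 | intermediate
19 | 3-hydroxy-4-(methoxymethoxy)-2-(3-methylbuta-1,2-dienyl)phenyl N,N-diethylcarbamate | CCN(CC)C(=O)Oc1ccc(OCOC)c(O)c1C=C=C(C)C | intermediate
20 | 8-(methoxymethoxy)-2,2-dimethyl-2H-chromen-5-yl N,N-diethylcarbamate | CCN(CC)C(=O)Oc1ccc(OCOC)c2OC(C)(C)C=Cc12 | intermediate
21 | 6-lithio derivative of 20 | CCN(CC)C(=O)Oc1c([Li])cc(OCOC)c2OC(C)(C)C=Cc12 | intermediate
22 | dimethyl [5-(diethylcarbamoyloxy)-8-(methoxymethoxy)-2,2-dimethyl-2H-chromen-6-yl]boronate | CCN(CC)C(=O)Oc1c(B(OC)OC)cc(OCOC)c2OC(C)(C)C=Cc12 | intermediate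
23 | 6-hydroxy-8-(methoxymethoxy)-2,2-dimethyl-2H-chromen-5-yl N,N-diethylcarbamate | CCN(CC)C(=O)Oc1c(O)cc(OCOC)c2OC(C)(C)C=Cc12 | intermediate
24 | 8-(methoxymethoxy)-2,2-dimethyl-6-[(2-methylbut-3-yn-2-yl)oxy]-2H-chromen-5-yl N,N-diethylcarbamate | CCN(CC)C(=O)Oc1c(OC(C)(C)C#C)cc(OCOC)c2OC(C)(C)C=Cc12 | intermediate
25 | 8-(methoxymethoxy)-2,2-dimethyl-6-[(2-methylbut-3-en-2-yl)oxy]-2H-chromen-5-yl N,N-diethylcarbamate | CCN(CC)C(=O)Oc1c(OC(C)(C)C=C)cc(OCOC)c2OC(C)(C)C=Cc12 | intermediate
26 | 7-prenyl-6-oxo-6,7-dihydrochromene dienone (Claisen intermediate, racemic at C-7, transient) | CCN(CC)C(=O)OC1=C2C=CC(C)(C)OC2=C(OCOC)C(CC=C(C)C)C1=O | intermediate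
27 | 6-hydroxy-8-(methoxymethoxy)-2,2-dimethyl-7-(3-methylbut-2-enyl)-2H-chromen-5-yl N,N-diethylcarbamate (ring B partner) | CC(C)=CCc1c(OCOC)c2OC(C)(C)C=Cc2c(OC(=O)N(CC)CC)c1O | intermediate
28 | sodium phenoxide of 27 | CC(C)=CCc1c(OCOC)c2OC(C)(C)C=Cc2c(OC(=O)N(CC)CC)c1[O-].[Na+] | intermediate
29 | ring A aryne (A-1≡A-6; A-2 prenyl, A-3 and A-5 MOM ethers) | CC(C)=CCC1=C(OCOC)C=C(OCOC)C#C1 | intermediate
30 | diaryl ether aryl anion (charge at A-6, carbamate still on O-5) | CC(C)=CCc1c(OCOC)c2OC(C)(C)C=Cc2c(OC(=O)N(CC)CC)c1Oc1c(CC=C(C)C)c(OCOC)cc(OCOC)[c-]1.[Na+] | intermediate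
31 | seven-membered cyclic tetrahedral adduct (alkoxide, racemic, transient) | CC(C)=CCc1c(OCOC)c2c(c3c1Oc1c(CC=C(C)C)c(OCOC)cc(OCOC)c1C([O-])(N(CC)CC)O3)C=CC(C)(C)O2.[Na+] | intermediate
32 | N,N-diethyl-2-{[5-hydroxy-8-(methoxymethoxy)-2,2-dimethyl-7-(3-methylbut-2-enyl)-2H-chromen-6-yl]oxy}-4,6-bis(methoxymethoxy)-3-(3-methylbut-2-enyl)benzamide | CC(C)=CCc1c(OCOC)c2OC(C)(C)C=Cc2c(O)c1Oc1c(CC=C(C)C)c(OCOC)cc(OCOC)c1C(=O)N(CC)CC | intermediate
33 | O-triflyl iminium triflate of 32 | CC(C)=CCc1c(OCOC)c2OC(C)(C)C=Cc2c(O)c1Oc1c(CC=C(C)C)c(OCOC)cc(OCOC)c1C(OS(=O)(=O)C(F)(F)F)=[N+](CC)CC.[O-]S(=O)(=O)C(F)(F)F | intermediate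
34 | cyclic aryloxy(diethyl)iminium triflate (ring C closed) | CC(C)=CCc1c(OCOC)c2c(c3c1Oc1c(CC=C(C)C)c(OCOC)cc(OCOC)c1C(=[N+](CC)CC)O3)C=CC(C)(C)O2.[O-]S(=O)(=O)C(F)(F)F | intermediate
35 | tris-MOM-protected depsidone | CC(C)=CCc1c(OCOC)c2c(c3c1Oc1c(CC=C(C)C)c(OCOC)cc(OCOC)c1C(=O)O3)C=CC(C)(C)O2 | intermediate
36 | target depsidone CNP0263700.0 (ring A: A-2 prenyl, A-3 OH, A-5 OH; ring B: C-7 prenyl, C-8 OH, fused 2,2-dimethylpyran ring D) | CC(C)=CCc1c(O)c2c(c3c1Oc1c(CC=C(C)C)c(O)cc(O)c1C(=O)O3)C=CC(C)(C)O2 | target

**Step count**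
- Total step count: 18.
- Longest linear sequence: 12 (steps 7–18). The ring A branch (steps 1–6) joins at step 16.

**Steps most likely to fail**

1. Step 16 (carries the label).
   - What may go wrong:
     - The aryl anion is protonated before it reaches the carbamate, either by adventitious water or by internal proton transfer from the allylic CH2 of the ring-B prenyl group.
     - The phenoxide adds to the wrong aryne carbon under the steric pressure of the A-2 prenyl group.
     - Base moves the carbamoyl group from O-5 to O-6 before arylation.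
   - Fallback: the two bond formations are separated, using established reaction types. The fallback sets out from 11 and 27.
     - Plain aryne O-arylation of the phenol (CsF, MeCN, rt), in which the medium protonates the aryl anion, should give the diaryl ether carbamate F1.
     - Excess LiN(i-Pr)2 in THF (0 °C → rt) then metalates F1 reversibly. Of the lithiated species only the A-6 lithio derivative F2 can be drained irreversibly.
     - The draining step is ring-to-ring carbamoyl transfer (directed remote metalation, remote anionic Fries rearrangement), with lithium activating the carbonyl.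
     - The sequence comes back to the route at 32.

2. Step 17.
   - What may go wrong:
     - The free phenol is O-sulfonylated in competition with amide activation.
     - The ortho MOM oxygen at A-5 takes part at the activated carbon.
     - The cyclic iminium salt opens towards amide and phenol during hydrolysis.
   - Fallback: the fallback sets out from 32 and changes the oxidation-state path.
     - Cp2Zr(H)Cl (excess, one equivalent being consumed by the phenol) in THF at rt should reduce the hindered tertiary amide to the aldehyde F3.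
     - Pinnick oxidation (NaClO2, NaH2PO4, 2-methylbut-2-ene, t-BuOH–H2O) should give the carboxylic acid F4.
     - Carbodiimide lactonisation (EDC·HCl, DMAP, CH2Cl2, high dilution), the classical closure of 2-(2-hydroxyaryloxy)benzoic acids, comes back to the route at 35.

3. Step 18.
   - What may go wrong:
     - The freed ortho-prenylphenols cyclise to chromans under acid catalysis.
     - Water or alcohol adds to the chromene double bond.
     - The lactone is solvolysed.
   - Fallback: the fallback sets out from 35 and avoids Brønsted acid.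
     - TMSOTf with 2,2′-bipyridyl (CH2Cl2, 0 °C → rt) should exchange the three acetals for silyl groups under buffered conditions, giving the tris(trimethylsilyl) ether F5.
     - Water at neutral pH then hydrolyses F5, and the sequence comes back to the route at 36.

**Further compounds**
F1 | step 16 | 6-[3,5-bis(methoxymethoxy)-2-(3-methylbut-2-enyl)phenoxy]-8-(methoxymethoxy)-2,2-dimethyl-7-(3-methylbut-2-enyl)-2H-chromen-5-yl N,N-diethylcarbamate | CC(C)=CCc1c(OCOC)c2OC(C)(C)C=Cc2c(OC(=O)N(CC)CC)c1Oc1cc(OCOC)cc(OCOC)c1CC=C(C)C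
F2 | step 16 | A-6 lithio derivative of F1 | CC(C)=CCc1c(OCOC)c2OC(C)(C)C=Cc2c(OC(=O)N(CC)CC)c1Oc1c(CC=C(C)C)c(OCOC)cc(OCOC)c1[Li]
F3 | step 17 | 2-{[5-hydroxy-8-(methoxymethoxy)-2,2-dimethyl-7-(3-methylbut-2-enyl)-2H-chromen-6-yl]oxy}-4,6-bis(methoxymethoxy)-3-(3-methylbut-2-enyl)benzaldehyde | CC(C)=CCc1c(OCOC)c2OC(C)(C)C=Cc2c(O)c1Oc1c(CC=C(C)C)c(OCOC)cc(OCOC)c1C=O
F4 | step 17 | 2-{[5-hydroxy-8-(methoxymethoxy)-2,2-dimethyl-7-(3-methylbut-2-enyl)-2H-chromen-6-yl]oxy}-4,6-bis(methoxymethoxy)-3-(3-methylbut-2-enyl)benzoic acid | CC(C)=CCc1c(OCOC)c2OC(C)(C)C=Cc2c(O)c1Oc1c(CC=C(C)C)c(OCOC)cc(OCOC)c1C(=O)O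
F5 | step 18 | tris(trimethylsilyl) ether of the target depsidone | CC(C)=CCc1c(O[Si](C)(C)C)c2c(c3c1Oc1c(CC=C(C)C)c(O[Si](C)(C)C)cc(O[Si](C)(C)C)c1C(=O)O3)C=CC(C)(C)O2
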